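**Strategy.** Ring A, the dearomatised triketone ring, is numbered as a cyclohexa-2,5-dien-1-one: C1 carbonyl, C2 butanoyl-bearing, C4 gem-dimethyl, C6 bridge-bearing. It is cut at C1–C2 and C5–C6. The feature exploited is the quaternary C4 flanked by two oxygenated ring carbons, which is a dimethylmalonyl unit. In one operation a β-amino ester enolate opens the enol lactone 3,3-dimethyl-6-propylpyran-2,4-dione (C5–C6), and the released diketonate closes onto the ester (C1–C2). Ring A, its butanoyl group and a CH2NMe2 bridge handle arise together. The resulting Mannich base then alkylates a B–C–D trimer built by quinone-methide couplings.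

Key step: step 3

Remark: the target has no stereocentre, and ring A compounds are written in the enol tautomer of the target. Rings are lettered A (dimethylated triketone ring), B and C (the two butanoylphloroglucinol rings, B next to A) and D (the C-methylated ring).

**Step 1**
Reactants: 1 pentan-2-one
Product: 2 trimethyl(pent-1-en-2-yloxy)silane
Conditions: LiN(iPr)2 (LDA), THF, −78 °C; then TMSCl, −78 °C → rt
Reagents that add atoms: chlorotrimethylsilane (TMSCl), C[Si](C)(C)Cl
Why: Kinetic deprotonation of the methyl ketone at CH3 by the hindered amide base at −78 °C, followed by O-silylation, should give the terminal silyl enol ether (kinetic enolate trapping).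

**Step 2**
Reactants: 2 trimethyl(pent-1-en-2-yloxy)silane; 3 2,2-dimethylpropanedioyl dichloride (dimethylmalonyl dichloride)
Product: 5 3,3-dimethyl-6-propyl-2H-pyran-2,4(3H)-dione, via diketo acid chloride 4 (not isolated)
Conditions: cat. ZnCl2, Et2O/CH2Cl2, slow addition of 2 to 3, 0 °C → rt; then Et3N, 0 °C
Reagents that add atoms: none
Why: Lewis-acid-catalysed C-acylation of the silyl enol ether by one COCl group (Mukaiyama-type acylation) should give β-diketone 4, whose butanoyl-side enol oxygen then closes on the second COCl to the six-membered enol lactone once Et3N takes up HCl; slow addition of 2 to excess 3 should hold back double acylation.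

**Step 3**
Reactants: 5 3,3-dimethyl-6-propyl-2H-pyran-2,4(3H)-dione; 6 methyl 3-(dimethylamino)propanoate
Product: 9 2-butanoyl-6-[(dimethylamino)methyl]-3,5-dihydroxy-4,4-dimethylcyclohexa-2,5-dien-1-one (Mannich base of butyrylfilicinic acid; internal salt), via lithium ester enolate 7 (not isolated), via acyclic triketo ester enolate 8 (not isolated)
Conditions: 6, LiN(iPr)2 (LDA), THF, −78 °C; cannulated into 5 (1 equiv), THF, −78 °C; then → 50 °C; AcOH
Reagents that add atoms: none
Why: Enolate 7 should add to the lactone carbonyl of 5 (C-2 of the pyranone, the future C5 of ring A), the best acyl donor in the molecule because its acyl group sits on an enol oxygen, and collapse of the adduct expels the ring oxygen as chelated lithium diketonate 8 (first C–C bond, C5–C6); on warming, the diketonate carbon of 8 attacks the methyl ester and methoxide leaves (second C–C bond, C1–C2), the triketone being deprotonated at once so that the sequence ends in a stabilised enolate. The closest known reaction type is a crossed Claisen acylation of an ester enolate by an enol lactone followed by a Dieckmann condensation, as in the alkoxide-induced isomerisation of enol lactones to cyclic 1,3-diketones and in enol-lactone acylations of the Fujimoto–Belleau type. The carbocycle closes in a 6-exo-trig mode, the enolate carbon attacking the ester carbonyl with the alkoxide leaving outside the ring. No stereocentre is created, since the C–H carbon between ketone and ester in 8 ends as an enol carbon. The step needs attack at the lactone carbonyl and not at the C4 ketone or C6 of 5, C- and not O-acylation in the closure, and survival of the β-amino group; these should be secured by irreversible acyl substitution at the enol ester against reversible addition at the hindered vinylogous-ester ketone, by lithium chelation and the thermodynamic sink of the triketone enolate, by inverse addition (so that 8 stays a monoanion whose keto ester remains electrophilic) and by the poor leaving-group ability of dimethylamide at −78 °C. Because C6 arrives already aminomethylated, the Mannich base never meets unsubstituted acylfilicinic acid, so the methylene-bis dimer of ring A cannot form.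

**Step 4**
Reactants: 10 benzene-1,3,5-triol (phloroglucinol)
Product: 11 1-(2,4,6-trihydroxyphenyl)butan-1-one (phlorobutyrophenone)
Conditions: butanoyl chloride (1 equiv), AlCl3, PhNO2, 60 °C; ice/aq. HCl
Reagents that add atoms: butanoyl chloride, CCCC(=O)Cl
Why: Friedel–Crafts C-acylation of the highly activated triol should stop at monoacylation, because the first chelated acyl group deactivates the ring.

**Step 5**
Reactants: 11 1-(2,4,6-trihydroxyphenyl)butan-1-one (two molecules enter each molecule of 14)
Product: 14 1,1'-[methylenebis(2,4,6-trihydroxy-3,1-phenylene)]dibutan-1-one, via hydroxymethyl phlorobutyrophenone 12 (not isolated), via ortho-quinone methide 13 (not isolated)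
Conditions: 37% aq. CH2O (0.25 equiv relative to 11), 1% aq. KOH (1 equiv), 0 °C → rt, Ar; then aq. HCl
Reagents that add atoms: formaldehyde, C=O; second molecule of 11, 1-(2,4,6-trihydroxyphenyl)butan-1-one, CCCC(=O)c1c(O)cc(O)cc1O
Why: Hydroxymethylation of the phenolate of a first molecule of 11 (Lederer–Manasse reaction) gives 12, which loses water to ortho-quinone methide 13, and the phenolate of a second molecule of 11 captures 13 at a nuclear carbon by Michael addition with re-aromatisation; keeping 11 in excess over formaldehyde should hold back higher oligomers, and unreacted 11 is recovered.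

**Step 6**
Reactants: 15 2-methylbenzene-1,3,5-triol
Product: 16 1-(2,4,6-trihydroxy-3-methylphenyl)butan-1-one
Conditions: butanoyl chloride (1 equiv), AlCl3, PhNO2, 60 °C; ice/aq. HCl
Reagents that add atoms: butanoyl chloride, CCCC(=O)Cl
Why: Friedel–Crafts C-acylation as in step 4; the two free nuclear positions of 15 are equivalent, so a single regioisomer should form.

**Step 7**
Reactants: 16 1-(2,4,6-trihydroxy-3-methylphenyl)butan-1-one
Product: 17 1-{3-[(dimethylamino)methyl]-2,4,6-trihydroxy-5-methylphenyl}butan-1-one
Conditions: bis(dimethylamino)methane (1.2 equiv), EtOH, 0 °C → rt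
Reagents that add atoms: bis(dimethylamino)methane, CN(C)CN(C)C
Why: Mannich aminomethylation at the only free nuclear position, the acidic phenol protonating the aminal to release the iminium ion; the low temperature should keep the Mannich base from going on to the methylene-bis dimer.

**Step 8**
Reactants: 14 1,1'-[methylenebis(2,4,6-trihydroxy-3,1-phenylene)]dibutan-1-one; 17 1-{3-[(dimethylamino)methyl]-2,4,6-trihydroxy-5-methylphenyl}butan-1-one
Product: 19 1-{3-[(3-butanoyl-2,4,6-trihydroxyphenyl)methyl]-5-[(3-butanoyl-2,4,6-trihydroxy-5-methylphenyl)methyl]-2,4,6-trihydroxyphenyl}butan-1-one (trimer B–C–D), via ortho-quinone methide 18 (not isolated)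
Conditions: 14 (3 equiv), 1,4-dioxane, 90 °C, N2 stream
Reagents that add atoms: none
Why: Thermal loss of dimethylamine from the zwitterionic Mannich base gives ortho-quinone methide 18, which a free nuclear carbon of 14 attacks in a Michael addition with re-aromatisation (quinone-methide alkylation of a phenol); the two free positions of symmetric 14 are equivalent, and its threefold excess should favour monoalkylation.

**Step 9**
Reactants: 19 trimer B–C–D; 9 2-butanoyl-6-[(dimethylamino)methyl]-3,5-dihydroxy-4,4-dimethylcyclohexa-2,5-dien-1-one
Product: 21 tetramer A–B–C–D (CNP0246352.0), via methylene triketone 20 (not isolated)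
Conditions: 9 (1.1 equiv), 1,4-dioxane, 60 °C, N2 stream
Reagents that add atoms: none
Why: The betaine should lose dimethylamine under mild heating (E1cB) to the doubly activated methylene triketone 20, which the single remaining nuclear C–H of ring B attacks in a Michael addition followed by re-aromatisation; no other carbon nucleophile is present, and the low temperature should limit exchange of the methylene bridges.

**Compound list**
1 | pentan-2-one | CCCC(C)=O | starting material
2 | trimethyl(pent-1-en-2-yloxy)silane | CCCC(=C)O[Si](C)(C)C | intermediate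
3 | 2,2-dimethylpropanedioyl dichloride | CC(C)(C(=O)Cl)C(=O)Cl | starting material
4 | 2,2-dimethyl-3,5-dioxooctanoyl chloride (not isolated) | CCCC(=O)CC(=O)C(C)(C)C(=O)Cl | intermediate
5 | 3,3-dimethyl-6-propyl-2H-pyran-2,4(3H)-dione | CCCC1=CC(=O)C(C)(C)C(=O)O1 | intermediate
6 | methyl 3-(dimethylamino)propanoate | COC(=O)CCN(C)C | starting material
7 | lithium enolate of methyl 3-(dimethylamino)propanoate (not isolated) | [Li+].COC(=O)[CH-]CN(C)C | intermediate
8 | lithium diketonate of methyl 2-[(dimethylamino)methyl]-4,4-dimethyl-3,5,7-trioxodecanoate (not isolated) | [Li+].CCCC(=O)[CH-]C(=O)C(C)(C)C(=O)C(CN(C)C)C(=O)OC | intermediate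
9 | 2-butanoyl-6-[(dimethylamino)methyl]-3,5-dihydroxy-4,4-dimethylcyclohexa-2,5-dien-1-one | CCCC(=O)C1=C(O)C(C)(C)C(O)=C(CN(C)C)C1=O | intermediate
10 | benzene-1,3,5-triol | Oc1cc(O)cc(O)c1 | starting material
11 | 1-(2,4,6-trihydroxyphenyl)butan-1-one | CCCC(=O)c1c(O)cc(O)cc1O | intermediate
12 | 1-[2,4,6-trihydroxy-3-(hydroxymethyl)phenyl]butan-1-one (not isolated) | CCCC(=O)c1c(O)cc(O)c(CO)c1O | intermediate
13 | 2-butanoyl-3,5-dihydroxy-6-methylidenecyclohexa-2,4-dien-1-one (not isolated) | C=C1C(=O)C(C(=O)CCC)=C(O)C=C1O | intermediate
14 | 1,1'-[methylenebis(2,4,6-trihydroxy-3,1-phenylene)]dibutan-1-one | CCCC(=O)c1c(O)cc(O)c(Cc2c(O)cc(O)c(C(=O)CCC)c2O)c1O | intermediate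
15 | 2-methylbenzene-1,3,5-triol | Cc1c(O)cc(O)cc1O | starting material
16 | 1-(2,4,6-trihydroxy-3-methylphenyl)butan-1-one | CCCC(=O)c1c(O)cc(O)c(C)c1O | intermediate
17 | 1-{3-[(dimethylamino)methyl]-2,4,6-trihydroxy-5-methylphenyl}butan-1-one | CCCC(=O)c1c(O)c(C)c(O)c(CN(C)C)c1O | intermediate
18 | 2-butanoyl-3,5-dihydroxy-4-methyl-6-methylidenecyclohexa-2,4-dien-1-one (not isolated) | C=C1C(=O)C(C(=O)CCC)=C(O)C(C)=C1O | intermediate
19 | trimer B–C–D, 1-{3-[(3-butanoyl-2,4,6-trihydroxyphenyl)methyl]-5-[(3-butanoyl-2,4,6-trihydroxy-5-methylphenyl)methyl]-2,4,6-trihydroxyphenyl}butan-1-one | CCCC(=O)c1c(O)cc(O)c(Cc2c(O)c(Cc3c(O)c(C)c(O)c(C(=O)CCC)c3O)c(O)c(C(=O)CCC)c2O)c1O | intermediate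
20 | 2-butanoyl-3-hydroxy-4,4-dimethyl-6-methylidenecyclohex-2-ene-1,5-dione (not isolated) | CCCC(=O)C1=C(O)C(C)(C)C(=O)C(=C)C1=O | intermediate
21 | tetramer A–B–C–D (CNP0246352.0): ring A of 9 joined through CH2 to the free nuclear position of ring B of 19 | CCCC(=O)C1=C(O)C(C)(C)C(O)=C(Cc2c(O)c(Cc3c(O)c(Cc4c(O)c(C)c(O)c(C(=O)CCC)c4O)c(O)c(C(=O)CCC)c3O)c(O)c(C(=O)CCC)c2O)C1=O | target

**Step count.** Total steps: 9. Longest linear sequence: 4 steps (for example steps 1, 2, 3 and 9).

**Steps most likely to fail**

Step 3. The enolate 7 may be consumed unproductively: by loss of lithium dimethylamide (retro-Michael) before or after acylation, by proton abstraction from the propyl CH2 of 5, or by stalling at the acyclic stage 8. Fallback, setting out from 5 and coming back at 9: the lithium enolate of methyl acetate (LiN(iPr)2, THF, −78 °C) takes the place of 7 in the same acylation–Dieckmann sequence. This enolate has no group to lose and tolerates excess base and a methoxide-driven closure at reflux. It should give 2-butanoyl-3,5-dihydroxy-4,4-dimethylcyclohexa-2,5-dien-1-one (butyrylfilicinic acid) F1. Aminomethylation of F1 at C6 with excess bis(dimethylamino)methane in EtOH at 0 °C then gives 9.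

Step 8. Alkylation of the second free ring of 14, statistical product distribution and bridge exchange at 90 °C may erode the monoalkylation. Fallback, setting out from 17 and 11 and coming back at 19: the chain is grown one ring at a time with the cheap monomer in excess. Mannich base 17 is heated with 11 (5 equiv, dioxane, 90 °C) to give the dimer C–D, 1-{3-[(3-butanoyl-2,4,6-trihydroxy-5-methylphenyl)methyl]-2,4,6-trihydroxyphenyl}butan-1-one F2. Aminomethylation of the one free position of ring C with bis(dimethylamino)methane gives the Mannich base of the dimer C–D, 1-{3-[(3-butanoyl-2,4,6-trihydroxy-5-methylphenyl)methyl]-5-[(dimethylamino)methyl]-2,4,6-trihydroxyphenyl}butan-1-one F3. Heating F3 with 11 (5 equiv) then gives 19.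

Step 9. Self-condensation of methylene triketone 20 and scrambling of the methylene bridges by retro-Michael and re-addition may compete with the cross-coupling. Fallback, setting out from 19 and coming back at 21: the polarity is reversed so that ring A acts only as the carbon acid. Trimer 19 is aminomethylated at its single free nuclear position with bis(dimethylamino)methane to give the Mannich base of trimer B–C–D F4. F4 is heated in dioxane with butyrylfilicinic acid F1 (prepared from 5 as in the fallback to step 3), whose C6 adds to the aromatic ortho-quinone methide under the conditions of step 8 to give 21.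

**Further compounds**
F1 | step 3 | 2-butanoyl-3,5-dihydroxy-4,4-dimethylcyclohexa-2,5-dien-1-one (butyrylfilicinic acid) | CCCC(=O)C1=C(O)C(C)(C)C(O)=CC1=O
F2 | step 8 | 1-{3-[(3-butanoyl-2,4,6-trihydroxy-5-methylphenyl)methyl]-2,4,6-trihydroxyphenyl}butan-1-one (dimer C–D) | CCCC(=O)c1c(O)cc(O)c(Cc2c(O)c(C)c(O)c(C(=O)CCC)c2O)c1O
F3 | step 8 | 1-{3-[(3-butanoyl-2,4,6-trihydroxy-5-methylphenyl)methyl]-5-[(dimethylamino)methyl]-2,4,6-trihydroxyphenyl}butan-1-one (Mannich base of dimer C–D) | CCCC(=O)c1c(O)c(CN(C)C)c(O)c(Cc2c(O)c(C)c(O)c(C(=O)CCC)c2O)c1O
F4 | step 9 | Mannich base of trimer B–C–D, 1-{3-[(3-butanoyl-5-[(dimethylamino)methyl]-2,4,6-trihydroxyphenyl)methyl]-5-[(3-butanoyl-2,4,6-trihydroxy-5-methylphenyl)methyl]-2,4,6-trihydroxyphenyl}butan-1-one | CCCC(=O)c1c(O)c(CN(C)C)c(O)c(Cc2c(O)c(Cc3c(O)c(C)c(O)c(C(=O)CCC)c3O)c(O)c(C(=O)CCC)c2O)c1O
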